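- With precatalyst at 0.02 mol% of the starting material, target plus starting material is very nearly an invariant of this closed flask, so you can follow one fraction, the target's.

| flask | starting material | precatalyst | added ligand | temperature | remark | time |
|---|---|---|---|---|---|---|
| Saturday's | 33 mM | 0.02 mol% | 15 µM | 5 °C | the very flask that is asked about, followed so far |  |
| Friday's | 33 mM | 0.04 mol% | 15 µM | 11 °C | run made earlier |  |
| flask | 33 mM | 0.02 mol% | 15 µM | 5 °C |  | 12 min |

- Saturday's (time / min: target / %): 0.833: 28.1; 2.00: 61.9; 4.00: 64.1; 10.0: 63.8
- Friday's (time / min: target / %): 0.333: 22.9; 0.833: 40.9; 1.50: 41.1; 2.50: 41.0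

(standard deviation of a reading: 0.3 percentage points)

- green: at 12 min add precatalyst, 100 % of the amount charged, then wait 12 min
- amber: at 12 min take out 90 % of the target then present, then wait 12 min
- grey: change nothing and wait 12 min more
- blue: at 12 min raise the temperature by 10 K, then wait 12 min

- target taken out counts as made
- the numbers in the tables scatter with a standard deviation of 0.3 percentage points
- additions bring no volume worth counting

* target, in percent of the starting material first charged, at 12 min
* which option adds most target ("none" when 2 percentage points or less is all one gets) (green / amber / grey / blue / none)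
* target present, with what was taken out counted in, in percent of the starting material first charged, after green
* target present, with what was taken out counted in, in percent of the starting material first charged, after blue

- Start with the main step, starting material to target, taken as reversible. A catalyst speeds both directions equally, so the resting ratio of target to starting material, the balance ratio, is its equilibrium constant (thermodynamic control). Saturday's run, which is the flask itself, rests at 63.9 %, so you read 1.77. That plateau is my answer for 12 min.
- Add temperature. Friday's run is warmer and rests at 41.0 %, a ratio of 0.695, lower despite twice the loading. I commit to balance over dead catalyst, though a stalled catalyst also gives a flat line. Taking the logarithm of the ratio as linear in inverse temperature gives a reading of −103 kJ mol⁻¹ for the reaction heat.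
- Add speed, solving both ends and joining them. Saturday's first reading gives the early line, and that line meets the ceiling 63.9 % at 1.90 min, sooner than 12 min, so the flask stands on its ceiling when you act.
- Add the options, assuming the catalyst still lives. Green and grey leave the ratio alone, so green stays at 63.9 %. Blue moves the ratio to 0.380, which is 27.5 % target. Amber removes 90 % of the target, and the remaining pool rebalances, gaining 21 percentage points, more than the margin, so I pick amber.
- The forecast gave 64 %, best none, 65.5 % after green and 64 % after blue, reading “protected catalyst that dies abruptly once the ligand reservoir is exhausted”, so it differs from my reckoning on the best option, on green and on blue.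
- The flask gives 63.9 %, best amber with 21 points gained, 63.9 % after green and 28.0 % after blue.

    starting complex ⇌ free enzyme + target (K = 0.0230 M, k = 1000 s⁻¹, Ea = 51.0 kJ mol⁻¹, ΔH = −52.0 kJ mol⁻¹)
    free enzyme → unfolded enzyme (k = 4.10 × 10⁻⁴ s⁻¹, Ea = 187 kJ mol⁻¹)
    starting material + free enzyme ⇌ starting complex (K = 77.0 M⁻¹, k = 2.30 × 10⁵ M⁻¹ s⁻¹, Ea = 13.0 kJ mol⁻¹, ΔH = −49.0 kJ mol⁻¹)
    free enzyme + added ligand ⇌ idle complex, settled at all times (K = 16000 M⁻¹, ΔH = −15.0 kJ mol⁻¹)
    precatalyst → free enzyme (k = 0.00240 s⁻¹, Ea = 91.0 kJ mol⁻¹)
    free enzyme ⇌ dormant form (K = 1.60, k = 0.00370 s⁻¹, Ea = 82.0 kJ mol⁻¹, ΔH = −70.0 kJ mol⁻¹)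
    (constants at 5 °C)

- In the flask, the step from starting complex to free enzyme + target had half its turnover behind it by 0.910 min and 99.5 % by 2.40 min, while precatalyst stood at 84.1 % of the catalyst charged at 1.20 min. Target stood at 63.9 % at 12.0 min, when precatalyst was down to 17.8 % of the catalyst charged and 94.8 % of the catalyst was still in a form that can turn over, and at 63.9 % at 120 min; amber's simulated gain stands beside the 21 points reckoned from 1.77.
- Take a repeat of the flask at −10 °C: the balance ratio 1.77, carried with −103 kJ mol⁻¹, becomes 22.3, which is 95.7 % target. The computed repeat gives 95.5 %.

(All runs come from a simulation for substances that don't exist; the scatter is artificial.)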